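Ring C is disconnected at C2–C3 and O1–C8a, which gives an aryl aldehyde (ring B with C2 and O1) and a 2-fluoroaryl methyl ketone (ring A with C4 and C3). The key step is a domino aldol/SNAr annulation run as a fluoride relay: a chiral ammonium fluoride unmasks a silyl enol ether, the ion-paired enolate adds to the aldehyde and sets C2, and the aldolate oxygen displaces fluoride at C8a, which the C4 carbonyl activates from the ortho position; the expelled fluoride carries the cycle on. The precursors are a fluorinated bis-MOM enol silane and a prenylated bis-MOM benzaldehyde; four MOM groups are removed at the end.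

Key step: step 6

Remark: 5-fluororesorcinol and 3-bromo-4,5-dihydroxybenzaldehyde are taken as catalogue chemicals. The (2S) centre corresponds to attack on the Si face of the aldehyde; the cinchona catalyst is used as the pseudoenantiomer that delivers this sense.

Step 1
Reactants: 1 5-fluororesorcinol (5-fluorobenzene-1,3-diol)
Product: 2 1-(2-fluoro-4,6-dihydroxyphenyl)ethan-1-one
Conditions: AcOH, BF3·OEt2, 90 °C; aqueous work-up
Reagents that add atoms: acetic acid, CC(=O)O
Why: Friedel–Crafts (Nencki-type) C-acylation of the resorcinol should go to C4, para to one hydroxyl and ortho to the other, the less hindered of the doubly activated positions, as it does with orcinol.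

Step 2
Reactants: 2 1-(2-fluoro-4,6-dihydroxyphenyl)ethan-1-one
Product: 3 1-[2-fluoro-4,6-bis(methoxymethoxy)phenyl]ethan-1-one
Conditions: NaH (2.2 equiv), MOMCl (2.4 equiv), DMF, 0 °C to rt
Reagents that add atoms: chloromethyl methyl ether (MOMCl), COCCl
Why: Williamson-type O-alkylation of both phenoxides, with NaH chosen because the hydroxyl ortho to the acetyl group is hydrogen-bonded to the carbonyl and is not alkylated reliably with amine bases.

Step 3
Reactants: 3 1-[2-fluoro-4,6-bis(methoxymethoxy)phenyl]ethan-1-one
Product: 4 {1-[2-fluoro-4,6-bis(methoxymethoxy)phenyl]ethenyloxy}trimethylsilane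
Conditions: LiN(iPr)2, THF, −78 °C; Me3SiCl, −78 to 0 °C; non-aqueous work-up (pentane, filtration)
Reagents that add atoms: chlorotrimethylsilane, C[Si](C)(C)Cl
Why: Kinetic deprotonation of the only enolisable position and O-silylation of the lithium enolate should give the silyl enol ether, the MOM ethers and the aryl fluoride being inert to the amide base at −78 °C.

Step 4
Reactants: 5 3-bromo-4,5-dihydroxybenzaldehyde
Product: 6 3-bromo-4,5-bis(methoxymethoxy)benzaldehyde
Conditions: MOMCl (2.5 equiv), iPr2NEt (3 equiv), CH2Cl2, 0 °C to rt
Reagents that add atoms: chloromethyl methyl ether (MOMCl), COCCl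
Why: O-alkylation of both catechol hydroxyls as MOM acetals, which removes the acidic protons before the cross-coupling and the fluoride-mediated key step.

Step 5
Reactants: 6 3-bromo-4,5-bis(methoxymethoxy)benzaldehyde
Product: 7 3,4-bis(methoxymethoxy)-5-(3-methylbut-2-en-1-yl)benzaldehyde
Conditions: tributyl(3-methylbut-2-en-1-yl)stannane (1.3 equiv), Pd(PPh3)4 (5 mol%), DMF, 90 °C
Reagents that add atoms: tributyl(3-methylbut-2-en-1-yl)stannane, CCCC[Sn](CCCC)(CCCC)CC=C(C)C
Why: Stille cross-coupling (oxidative addition of the aryl bromide to zerovalent palladium, transmetalation, reductive elimination at the less hindered allyl terminus) should install the linear prenyl group and tolerates the aldehyde and the MOM ethers.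

Step 6
Reactants: 4 {1-[2-fluoro-4,6-bis(methoxymethoxy)phenyl]ethenyloxy}trimethylsilane; 7 3,4-bis(methoxymethoxy)-5-(3-methylbut-2-en-1-yl)benzaldehyde
Product: 9 (2S)-2-[3,4-bis(methoxymethoxy)-5-(3-methylbut-2-en-1-yl)phenyl]-5,7-bis(methoxymethoxy)-2,3-dihydro-4H-chromen-4-one, via ammonium (S)-aldolate 8 (not isolated)
Conditions: 4 (1.3 equiv), N-(9-anthracenylmethyl)-O-benzylcinchoninium or -cinchonidinium bifluoride (10 mol%, the salt of the handedness required for (S)-8), 4 Å molecular sieves, THF–toluene, −50 °C, then 0 °C; pH 7 phosphate buffer quench at 0 °C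
Reagents that add atoms: none
Why: Proposed new method: fluoride from the catalyst cleaves the O–Si bond of 4, the enolate ion-paired to the cinchona-derived cation adds to the Si face of aldehyde 7 (C2–C3 bond, C2 set as S), and the resulting naked alkoxide 8 attacks C8a of ring A by intramolecular SNAr through a Meisenheimer complex stabilised by the ortho C4 carbonyl (O1–C8a bond), expelling the fluoride that desilylates the next molecule of 4, so that fluorotrimethylsilane is the only by-product. The closest known reaction types are the chiral quaternary ammonium fluoride-initiated Mukaiyama aldol addition of ketone silyl enol ethers to aryl aldehydes and the domino aldol–SNAr annulation of ortho-fluoroaryl carbonyl compounds; their merger into a fluoride-relay cycle is the new element. Ring C closes by addition–elimination at the sp2 carbon C8a in a six-membered transition state (O1, C2, C3, C4, C4a, C8a) that brings the C4 carbonyl into the plane of ring A. The C2 stereocentre is controlled by the chiral cation in the aldol addition and is untouched by the ring closure, since the C2–O1 bond is never broken. The step needs ring closure to outrun retro-aldol cleavage and E1cB dehydration of the aldolate; the ortho-acyl activation of the C–F bond, the non-coordinating cation, the low temperature and the reversible O-silylation of 8 by 4 (a configurationally stable reservoir that fluoride reopens) are relied on for this, and the aprotic medium with a buffered cold quench disfavours chalcone formation and base-induced opening of ring C in the product.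

Step 7
Reactants: 9 (2S)-2-[3,4-bis(methoxymethoxy)-5-(3-methylbut-2-en-1-yl)phenyl]-5,7-bis(methoxymethoxy)-2,3-dihydro-4H-chromen-4-one
Product: 10 sigmoidin B, (2S)-2-[3,4-dihydroxy-5-(3-methylbut-2-en-1-yl)phenyl]-5,7-dihydroxy-2,3-dihydro-4H-chromen-4-one
Conditions: HCl (3 M aq), MeOH, 40 °C
Reagents that add atoms: none
Why: Acid-catalysed acetal methanolysis should remove all four MOM groups under conditions mild enough to leave the prenyl alkene intact and not to open ring C, so the C2 configuration is kept.

Compound list
1 | 5-fluororesorcinol (5-fluorobenzene-1,3-diol) | Oc1cc(O)cc(F)c1 | starting material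
2 | 1-(2-fluoro-4,6-dihydroxyphenyl)ethan-1-one | CC(=O)c1c(O)cc(O)cc1F | intermediate
3 | 1-[2-fluoro-4,6-bis(methoxymethoxy)phenyl]ethan-1-one | CC(=O)c1c(OCOC)cc(OCOC)cc1F | intermediate
4 | {1-[2-fluoro-4,6-bis(methoxymethoxy)phenyl]ethenyloxy}trimethylsilane | C=C(O[Si](C)(C)C)c1c(OCOC)cc(OCOC)cc1F | intermediate
5 | 3-bromo-4,5-dihydroxybenzaldehyde | O=Cc1cc(O)c(O)c(Br)c1 | starting material
6 | 3-bromo-4,5-bis(methoxymethoxy)benzaldehyde | O=Cc1cc(OCOC)c(OCOC)c(Br)c1 | intermediate
7 | 3,4-bis(methoxymethoxy)-5-(3-methylbut-2-en-1-yl)benzaldehyde | CC(C)=CCc1cc(C=O)cc(OCOC)c1OCOC | intermediate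
8 | (S)-aldolate, the alkoxide of (3S)-1-[2-fluoro-4,6-bis(methoxymethoxy)phenyl]-3-hydroxy-3-[3,4-bis(methoxymethoxy)-5-(3-methylbut-2-en-1-yl)phenyl]propan-1-one, ion-paired to the cinchona-derived cation (anion shown) | CC(C)=CCc1cc([C@@H]([O-])CC(=O)c2c(OCOC)cc(OCOC)cc2F)cc(OCOC)c1OCOC | intermediate
9 | (2S)-2-[3,4-bis(methoxymethoxy)-5-(3-methylbut-2-en-1-yl)phenyl]-5,7-bis(methoxymethoxy)-2,3-dihydro-4H-chromen-4-one | CC(C)=CCc1cc([C@@H]2CC(=O)c3c(OCOC)cc(OCOC)cc3O2)cc(OCOC)c1OCOC | intermediate
10 | sigmoidin B, (2S)-2-[3,4-dihydroxy-5-(3-methylbut-2-en-1-yl)phenyl]-5,7-dihydroxy-2,3-dihydro-4H-chromen-4-one | CC(C)=CCc1cc([C@@H]2CC(=O)c3c(O)cc(O)cc3O2)cc(O)c1O | target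

Total step count: 7. Longest linear sequence: 5 steps (steps 1, 2, 3, 6, 7).

Steps most likely to fail

Step 6. The aldolate may equilibrate by retro-aldol cleavage before the ring closes, which would erode the enantiomeric purity. The facial selectivity of the ion-paired enolate may be modest. Dehydration to the chalcone, or base-induced opening of ring C in the product, may compete with the relay. The fallback uses known chemistry and separates the two bond formations. It sets out from 4 and 7 with a Lewis-base-activated Mukaiyama aldol addition (SiCl4, 5 mol% of the 1,1'-binaphthyl-2,2'-diamine-derived bisphosphoramide enantiomer that directs attack to the Si face, iPr2NEt, CH2Cl2, −78 °C; KF/KH2PO4 work-up), a reaction established for methyl ketone silyl enol ethers and aryl aldehydes. This would give (3S)-1-[2-fluoro-4,6-bis(methoxymethoxy)phenyl]-3-hydroxy-3-[3,4-bis(methoxymethoxy)-5-(3-methylbut-2-en-1-yl)phenyl]propan-1-one F1. The alkoxide of F1 is then closed by intramolecular SNAr (KN(SiMe3)2, 18-crown-6, THF, −40 to 0 °C), which comes back to the route at 9.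

Step 5. Allylic transposition during transmetalation or reductive elimination may deliver the branched 1,1-dimethylallyl isomer beside the linear prenyl product. The fallback sets out from 6 with a Stille coupling of allyltributylstannane (Pd(PPh3)4, DMF, 90 °C), in which transposition is degenerate. This would give 3,4-bis(methoxymethoxy)-5-(prop-2-en-1-yl)benzaldehyde F2. Cross-metathesis of F2 with excess 2-methyl-2-butene (second-generation Grubbs catalyst, CH2Cl2, 40 °C) then comes back to the route at 7.

Step 7. Under Brønsted acid the prenyl group may cyclise onto the freed neighbouring 4'-hydroxyl to a dimethylchroman, or the alkene may add methanol or water. The fallback sets out from 9 and transfers the MOM groups under aprotic, buffered conditions (Me3SiOTf, 2,2'-bipyridyl, CH2Cl2, 0 °C), which would convert the aryl MOM ethers into (2S)-2-[3,4-bis(trimethylsilyloxy)-5-(3-methylbut-2-en-1-yl)phenyl]-5,7-bis(trimethylsilyloxy)-2,3-dihydro-4H-chromen-4-one F3. Neutral aqueous hydrolysis of F3 then comes back to the route at 10.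

Further compounds
F1 | step 6 | (3S)-1-[2-fluoro-4,6-bis(methoxymethoxy)phenyl]-3-hydroxy-3-[3,4-bis(methoxymethoxy)-5-(3-methylbut-2-en-1-yl)phenyl]propan-1-one | CC(C)=CCc1cc([C@@H](O)CC(=O)c2c(OCOC)cc(OCOC)cc2F)cc(OCOC)c1OCOC
F2 | step 5 | 3,4-bis(methoxymethoxy)-5-(prop-2-en-1-yl)benzaldehyde | C=CCc1cc(C=O)cc(OCOC)c1OCOC
F3 | step 7 | (2S)-2-[3,4-bis(trimethylsilyloxy)-5-(3-methylbut-2-en-1-yl)phenyl]-5,7-bis(trimethylsilyloxy)-2,3-dihydro-4H-chromen-4-one | CC(C)=CCc1cc([C@@H]2CC(=O)c3c(O[Si](C)(C)C)cc(O[Si](C)(C)C)cc3O2)cc(O[Si](C)(C)C)c1O[Si](C)(C)C
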